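The cyclohexenone ring (C1 ketone, C2 bearing C7H2OH, C3 vinylic CH, C4 isobutyrate carbinol, C5 isopropyl carbon, C6 hydroxytiglate carbinol) is opened at C2=C3 and C1–C6. The feature exploited: C6–C1(=O)–C2(C7)=C3 is an oxidised conjugated diene whose C1–C2–C7 core is propargyl alcohol. A tandem enyne cross-metathesis/ring-closing metathesis inserts a propargyl silyl ether between the two alkene termini of an acyclic, enantiopure 1,5-diene ester that already carries C4 and C5, building the carbocycle as a cyclohexa-1,3-diene in one operation. The diene ester comes from an anti-selective asymmetric allylboration. Site- and face-selective dihydroxylation of C1=C6 and allylic oxidation then give the 6-hydroxyenone.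

Key step: step 3

Remark on the chemistry: the ring numbering C1–C7 defined above is used for all intermediates, acyclic ones included. In the target, C6–O is trans to the C5 isopropyl group and C4–O is cis to it (4S,5S,6R). Commercial crotonaldehyde is taken as the E isomer. Its alkene geometry does not matter for the target, because that terminus leaves as propene in step 3.

Step 1
Reactants: 1 (E)-4-methylpent-2-ene; 2 (+)-B-methoxydiisopinocampheylborane, (+)-Ipc2BOMe, derived from (−)-α-pinene; 3 (E)-but-2-enal (crotonaldehyde)
Product: 8 (3R,4S,5E)-3-isopropylhepta-1,5-dien-4-ol (anti isomer), via allylpotassium 4 (not isolated), via borate complex 5 (not isolated), via allylborane 6 (not isolated), via borinate 7 (not isolated)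
Conditions: n-BuLi, KOtBu, THF, −78 to −50 °C; 2, −78 °C; BF3·OEt2, −78 °C; 3, −78 °C; then NaOH, H2O2, 0 °C to rt
Reagents that add atoms: none
Why: Brown-type asymmetric allylboration: superbase metalation at the methyl group keeps the E geometry, the closed chair (Zimmerman–Traxler) transition state turns E into the anti C4/C5 relationship, and the isopinocampheyl groups from (−)-α-pinene steer the allyl unit to the Re face of 3, which sets C4 (S) and with it C5 (R in this compound).

Step 2
Reactants: 8 (3R,4S,5E)-3-isopropylhepta-1,5-dien-4-ol
Product: 9 (3R,4S,5E)-3-isopropylhepta-1,5-dien-4-yl 2-methylpropanoate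
Conditions: (iPrCO)2O, Et3N, DMAP (cat.), CH2Cl2, 0 °C to rt
Reagents that add atoms: isobutyric anhydride, CC(C)C(=O)OC(=O)C(C)C
Why: DMAP-catalysed acyl transfer takes place at oxygen, so C4 is retained, the final isobutyrate is installed early, and the neighbouring C3 propenyl group is made less reactive toward the metathesis catalyst.

Step 3
Reactants: 9 (3R,4S,5E)-3-isopropylhepta-1,5-dien-4-yl 2-methylpropanoate; 10 tert-butyldimethyl(prop-2-yn-1-yloxy)silane
Product: 11 (1R,6R)-3-{[(tert-butyldimethylsilyl)oxy]methyl}-6-isopropylcyclohexa-2,4-dien-1-yl 2-methylpropanoate (ester oxygen and isopropyl cis)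
Conditions: second-generation Hoveyda–Grubbs catalyst RuCl2(H2IMes)(=CH-C6H4-2-OiPr) (cat.), 1,4-benzoquinone (cat.), 10 (2 equiv, slow addition), toluene (dilute), 60 °C, argon sparge
Reagents that add atoms: none
Why: The catalyst loads on the only terminal alkene of 9 to give the alkylidene Ru=C6H, which inserts the terminal alkyne 10 with the usual 1,3-regiochemistry (C6 bonds to the unsubstituted C1, ruthenium moves to C2) and so forms C1=C6 and the vinylcarbene Ru=C2(CH2OTBS). This carbene closes the ring by metathesis onto the C3 propenyl group, forming C2=C3 and expelling Ru=CHCH3, which exchanges with the vinyl group of the next molecule of 9 and leaves as propene. The closest known reaction type is the tandem enyne cross-metathesis/ring-closing metathesis of hexa-1,5-diene or cycloocta-1,5-diene with terminal alkynes, which gives 2-substituted cyclohexa-1,3-dienes. The single ring formed is the six-membered carbocycle, closed by [2+2] cycloaddition/cycloreversion of the C2 carbene on the C3 alkene, which is possible only from a Z-configured C1=C6 bond; E-configured open-chain material should re-enter through secondary metathesis at that disubstituted bond, with the conjugated ring plus volatile propene as the sink. No stereocentre is created, and C4 and C5 are spectators under these neutral conditions. The step needs site selectivity between the two alkenes of 9, secured by the 1,2-disubstitution of the C3 alkene and its electron-withdrawing allylic ester, and it needs ring closure to outrun a second alkyne insertion, secured by slow addition of 10 at high dilution.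

Step 4
Reactants: 11 the cyclohexa-1,3-diene of step 3
Product: 12 (1S,4S,5R,6R)-3-{[(tert-butyldimethylsilyl)oxy]methyl}-4,5-dihydroxy-6-isopropylcyclohex-2-en-1-yl 2-methylpropanoate (C1–OH and C6–OH cis to each other, both trans to isopropyl and to the isobutyrate)
Conditions: OsO4 (cat.), NMO (1 equiv), acetone/H2O, 0 °C
Reagents that add atoms: N-methylmorpholine N-oxide, C[N+]1([O-])CCOCC1; water, O; OsO4 (catalytic oxygen carrier), O=[Os](=O)(=O)=O
Why: Upjohn dihydroxylation: OsO4 adds suprafacially to the cis-disubstituted C1=C6 bond, which is less hindered and more electron-rich than trisubstituted C2=C3 with its two allylic C–O bonds, and it approaches the face anti to the cis-disposed C4 ester and C5 isopropyl groups, which sets C6 (R, oxygen trans to isopropyl) and a transient C1 carbinol.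

Step 5
Reactants: 12 the cis-diol of step 4
Product: 13 (1S,5R,6R)-3-{[(tert-butyldimethylsilyl)oxy]methyl}-5-hydroxy-6-isopropyl-4-oxocyclohex-2-en-1-yl 2-methylpropanoate (6-hydroxyenone in ring numbering)
Conditions: activated MnO2, CH2Cl2, rt
Reagents that add atoms: none
Why: MnO2 allylic oxidation is chemoselective for the allylic C1 carbinol over the saturated C6 carbinol, so the C1=O/C2=C3 enone is formed, the auxiliary C1 stereocentre is erased and C6 is left untouched.

Step 6
Reactants: 14 (tert-butyldimethylsilyloxy)acetaldehyde; 15 ethyl 2-(triphenylphosphoranylidene)propanoate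
Product: 16 ethyl (E)-4-[(tert-butyldimethylsilyl)oxy]-2-methylbut-2-enoate
Conditions: CH2Cl2, rt
Reagents that add atoms: none
Why: Wittig olefination with a stabilised, α-branched ylide should give the E (tiglate-type) trisubstituted enoate under thermodynamic control of oxaphosphetane formation.

Step 7
Reactants: 16 ethyl (E)-4-[(tert-butyldimethylsilyl)oxy]-2-methylbut-2-enoate
Product: 17 (E)-4-[(tert-butyldimethylsilyl)oxy]-2-methylbut-2-enoic acid
Conditions: LiOH, THF/MeOH/H2O, rt; then dilute HCl to pH 4, 0 °C
Reagents that add atoms: lithium hydroxide, [Li+].[OH-]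
Why: Saponification cleaves the ethyl ester by acyl–oxygen fission, while the primary silyl ether and the E alkene tolerate mild hydroxide and a brief, cold, weakly acidic work-up.

Step 8
Reactants: 13 the 6-hydroxyenone of step 5; 17 (E)-4-[(tert-butyldimethylsilyl)oxy]-2-methylbut-2-enoic acid
Product: 18 (1R,5S,6S)-3-{[(tert-butyldimethylsilyl)oxy]methyl}-5-(isobutyryloxy)-6-isopropyl-2-oxocyclohex-3-en-1-yl (E)-4-[(tert-butyldimethylsilyl)oxy]-2-methylbut-2-enoate (bis-silyl ether of the target)
Conditions: DCC, DMAP (cat.), CH2Cl2, 0 °C to rt
Reagents that add atoms: none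
Why: Steglich esterification acylates the only free hydroxyl at oxygen, so C6 is retained, and the tiglate-type E geometry is the stable one and should not isomerise under DMAP catalysis.

Step 9
Reactants: 18 the bis-silyl ether of step 8
Product: 19 target CNP0254776.1, (1R,5S,6S)-3-(hydroxymethyl)-5-(isobutyryloxy)-6-isopropyl-2-oxocyclohex-3-en-1-yl (E)-4-hydroxy-2-methylbut-2-enoate
Conditions: HF·pyridine, pyridine, THF, 0 °C to rt
Reagents that add atoms: none
Why: Fluoride-driven desilylation in a buffered, non-basic medium removes both primary allylic silyl ethers in one operation without touching the two esters, the enone or the base-sensitive C6 centre.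

Compound list
1 | (E)-4-methylpent-2-ene | C/C=C/C(C)C | starting material
2 | (+)-B-methoxydiisopinocampheylborane, from (−)-α-pinene | COB([C@H]1C[C@H]2C[C@@H]([C@@H]1C)C2(C)C)[C@H]1C[C@H]2C[C@@H]([C@@H]1C)C2(C)C | starting material
3 | (E)-but-2-enal | C/C=C/C=O | starting material
4 | potassium (E)-4-methylpent-2-en-1-ide | [K+].[CH2-]/C=C/C(C)C | intermediate
5 | potassium methoxy[(E)-4-methylpent-2-en-1-yl]diisopinocampheylborate | [K+].CO[B-](C/C=C/C(C)C)([C@H]1C[C@H]2C[C@@H]([C@@H]1C)C2(C)C)[C@H]1C[C@H]2C[C@@H]([C@@H]1C)C2(C)C | intermediate
6 | [(E)-4-methylpent-2-en-1-yl]diisopinocampheylborane | CC(C)/C=C/CB([C@H]1C[C@H]2C[C@@H]([C@@H]1C)C2(C)C)[C@H]1C[C@H]2C[C@@H]([C@@H]1C)C2(C)C | intermediate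
7 | diisopinocampheylborinic ester of 8 | C/C=C/[C@H](OB([C@H]1C[C@H]2C[C@@H]([C@@H]1C)C2(C)C)[C@H]1C[C@H]2C[C@@H]([C@@H]1C)C2(C)C)[C@@H](C=C)C(C)C | intermediate
8 | (3R,4S,5E)-3-isopropylhepta-1,5-dien-4-ol | C/C=C/[C@H](O)[C@@H](C=C)C(C)C | intermediate
9 | (3R,4S,5E)-3-isopropylhepta-1,5-dien-4-yl 2-methylpropanoate | C/C=C/[C@H](OC(=O)C(C)C)[C@@H](C=C)C(C)C | intermediate
10 | tert-butyldimethyl(prop-2-yn-1-yloxy)silane | C#CCO[Si](C)(C)C(C)(C)C | starting material
11 | (1R,6R)-3-{[(tert-butyldimethylsilyl)oxy]methyl}-6-isopropylcyclohexa-2,4-dien-1-yl 2-methylpropanoate | C1=CC(CO[Si](C)(C)C(C)(C)C)=C[C@H](OC(=O)C(C)C)[C@@H]1C(C)C | intermediate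
12 | (1S,4S,5R,6R)-3-{[(tert-butyldimethylsilyl)oxy]methyl}-4,5-dihydroxy-6-isopropylcyclohex-2-en-1-yl 2-methylpropanoate | O[C@H]1[C@@H](O)C(CO[Si](C)(C)C(C)(C)C)=C[C@H](OC(=O)C(C)C)[C@@H]1C(C)C | intermediate
13 | (1S,5R,6R)-3-{[(tert-butyldimethylsilyl)oxy]methyl}-5-hydroxy-6-isopropyl-4-oxocyclohex-2-en-1-yl 2-methylpropanoate | O[C@H]1C(=O)C(CO[Si](C)(C)C(C)(C)C)=C[C@H](OC(=O)C(C)C)[C@@H]1C(C)C | intermediate
14 | (tert-butyldimethylsilyloxy)acetaldehyde | O=CCO[Si](C)(C)C(C)(C)C | starting material
15 | ethyl 2-(triphenylphosphoranylidene)propanoate | CCOC(=O)C(C)=P(c1ccccc1)(c1ccccc1)c1ccccc1 | starting material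
16 | ethyl (E)-4-[(tert-butyldimethylsilyl)oxy]-2-methylbut-2-enoate | CCOC(=O)/C(C)=C/CO[Si](C)(C)C(C)(C)C | intermediate
17 | (E)-4-[(tert-butyldimethylsilyl)oxy]-2-methylbut-2-enoic acid | OC(=O)/C(C)=C/CO[Si](C)(C)C(C)(C)C | intermediate
18 | bis(tert-butyldimethylsilyl) ether of the target | C/C(=C\CO[Si](C)(C)C(C)(C)C)C(=O)O[C@H]1C(=O)C(CO[Si](C)(C)C(C)(C)C)=C[C@H](OC(=O)C(C)C)[C@@H]1C(C)C | intermediate
19 | CNP0254776.1 | C/C(=C\CO)C(=O)O[C@H]1C(=O)C(CO)=C[C@H](OC(=O)C(C)C)[C@@H]1C(C)C | target

Total step count: 9. Longest linear sequence: 7 (steps 1, 2, 3, 4, 5, 8, 9).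

Steps most likely to fail

**Step 3.**
- What may go wrong:
  - The irreversible alkyne insertion may deliver the E-configured vinylcarbene, which cannot cyclise and drains into open-chain trienes or alkyne oligomers.
  - Competing loading of ruthenium on the C3 alkene would give the regioisomeric ring.
  - The cyclohexadienyl ester may lose isobutyric acid and aromatise.
- Fallback (from 9 and 10, back to the route at 11): the alkyne insertion is separated from ring formation. Alkyne 10 is first converted with ethene (1 atm, second-generation Grubbs catalyst, CH2Cl2, rt) into 2-{[(tert-butyldimethylsilyl)oxy]methyl}buta-1,3-diene F1. F1 and 9 are then joined by olefin cross-metathesis between their two monosubstituted vinyl groups to give the open-chain tetraene F2, whose Z isomer closes onto the C3 propenyl group to give 11.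
- Why it helps: every event is now reversible olefin metathesis. E-configured tetraene is therefore recycled, alkyne oligomerisation is excluded, and the pairing of the two most reactive alkene termini fixes the regiochemistry.

**Step 4.**
- What may go wrong: osmylation may compete at C2=C3, a second osmylation may follow the first, or the diene may aromatise during handling.
- Fallback (from 11, back to the route at 13, passing by 12): crude 11 is epoxidised with dimethyldioxirane in acetone at low temperature under neutral conditions, on the face anti to the C4 and C5 substituents, to give the C1–C6 vinyl epoxide F3. Mild hydrolytic opening at the allylic C1 position (H2O/THF, catalytic pyridinium p-toluenesulfonate) gives the trans-diol F4. Its C1 configuration is irrelevant, and MnO2 oxidises its allylic carbinol to 13.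
- Why it helps: the C6–O bond is never broken, so C6 keeps the configuration set by the epoxidation.

**Step 1.**
- What may go wrong: the allylpotassium may lose E geometry, or metalation may occur at the isopropyl methine. Either would erode the anti/syn purity. Separation of the small dienol from isopinocampheol may also be troublesome.
- Fallback (from 3, back to the route at 8): a geometrically defined, isolable reagent and a catalytic source of chirality are used. Commercial allylboronic acid pinacol ester is cross-metathesised with 3-methylbut-1-ene (second-generation Grubbs catalyst) to give the (E)-allylboronate F5. F5 adds to 3 under catalysis by a BINOL-derived TRIP phosphoric acid through the same closed chair, giving the borate ester F6, which is hydrolysed on work-up to 8.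
- Choice of catalyst enantiomer: the antipode that directs Re-face attack is needed. This is expected to be R, and the other antipode is taken if the sense of induction proves opposite.

Further compounds
F1 | step 3 | 2-{[(tert-butyldimethylsilyl)oxy]methyl}buta-1,3-diene | C=CC(=C)CO[Si](C)(C)C(C)(C)C
F2 | step 3 | open-chain tetraene, Z at C1=C6, (4S,5R) in ring numbering | C/C=C/[C@H](OC(=O)C(C)C)[C@@H](/C=C\C(=C)CO[Si](C)(C)C(C)(C)C)C(C)C
F3 | step 4 | C1–C6 vinyl epoxide of 11, oxygen trans to isopropyl | O1[C@H]2[C@@H]1C(CO[Si](C)(C)C(C)(C)C)=C[C@H](OC(=O)C(C)C)[C@@H]2C(C)C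
F4 | step 4 | trans-diol, C1 epimer of 12 | O[C@H]1[C@H](O)C(CO[Si](C)(C)C(C)(C)C)=C[C@H](OC(=O)C(C)C)[C@@H]1C(C)C
F5 | step 1 | (E)-4,4,5,5-tetramethyl-2-(4-methylpent-2-en-1-yl)-1,3,2-dioxaborolane | CC(C)/C=C/CB1OC(C)(C)C(C)(C)O1
F6 | step 1 | pinacol borate ester of 8 | C/C=C/[C@H](OB1OC(C)(C)C(C)(C)O1)[C@@H](C=C)C(C)C
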